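The readings were computed for substances that don't exist; scatter was added.

The molar minute, reagent charge multiplied by time, was the unit this meeting agreed to measure the flask in, and these minutes record how it got there.

| setting | grey | green | ochre |
|---|---|---|---|
| starting material | 0.600 M | 0.600 M | 0.180 M |
| reagent | 0.600 M | 0.900 M | 0.180 M |
| time |  |  | 110 min |

| grey run: time / min | grey run: [product] / M | green run: time / min | green run: [product] / M |
|---|---|---|---|
| 16 | 0.2073 | 16 | 0.2879 |
| 31 | 0.2883 | 31 | 0.3790 |
| 47 | 0.3273 | 47 | 0.4156 |
| 63 | 0.3481 | 63 | 0.4349 |
| 79 | 0.3637 | 79 | 0.4436 |
| 94 | 0.3672 | 94 | 0.4435 |
| 110 | 0.3701 | 110 | 0.4463 |

(scatter of a reading: 0.002 M)

- Overall: starting material + reagent -> product.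
- Constant volume, constant temperature.
- Readings of a species count what is bound in complexes too.
- An order is taken over about fifteen percent of the charge, up and down.

* the power of [reagent] that the first rate follows, about the charge of the grey run; measure it at two percent of starting material made into product
* product in the ochre run at 110 min, as a share of the starting material charged

The first speaker noted that product levels off near 61.7% of the starting material charged in the grey run and 74.4% in the green run, and proposed that these levels are equilibria. The second speaker reckoned an equilibrium constant from the last reading of each run, found 7.00 L mol⁻¹ for grey and 6.40 L mol⁻¹ for green, judged grey larger than a scatter of 0.002 M explains, and argued that the level may instead be a selectivity, with starting material shared between product and a competing path that also takes two partners.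

The chair then took equal charges as the zero of the scale. Grey and ochre both charge starting material and reagent equally, so if every step takes two partners, the ochre dilution by 3.33 merely stretches the clock, and equal molar minutes give equal fractions of the charge. She therefore defined the matched time, the time in the grey run that holds the same molar minutes as the flask in question, and for the ochre run it comes to 33.0 min. The grey readings at 31 min and 47 min, interpolated, give 48.9% of the charge, which the meeting adopted as its reckoning. For the order it took the first power of reagent, since the first readings stand in the ratio 1.39 against a charge ratio of 1.50.

The forecast, for which the levelling “points to a reversible” reaction, gave 39.2% and an order of 1. The flask gives 50.4% and an order of 0.96.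

    starting material + reagent ⇌ intermediate, settled at all times (0.4030 L mol⁻¹)
    starting material + reagent → product (0.1320 L mol⁻¹ min⁻¹)
    2 starting material → homo dimer (0.09660 L mol⁻¹ min⁻¹)
    2 starting material ⇌ idle substrate dimer, settled at all times (1.230 L mol⁻¹)

Product in the grey run reaches half of the charge at 35.4 min, against the ochre matched time of 33.0 min. Product in the green run reaches a quarter of the charge at 6.11 min, a matched time of 9.16 min against 9.66 min in the grey run. The conversion of two starting material into homo dimer costs the ochre run 17 percentage points of product at 110 min, for with that step taken away the same run gives 67.3% instead of 50.4%, and that difference is 34% of what is missing from the charge.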